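Think of a small charge first: the dimer step goes with the square of the substrate, the gas step with its first power, so a smaller charge gives the gas step a larger share. The flask you take over is no small charge.

substrate 1.5 M; gas phase 200 mM (held); time 6.0 d

- amount of target at 6.0 d, in percent of the substrate charged
- the change that raises the amount of target at 6.0 d, in percent of the substrate charged most ("none" if none brings more than 2 percentage points) (west / south / none)
- amount of target at 6.0 d, in percent of the substrate charged, after south

    2 substrate → homo dimer (k1 = 0.044 /M/h)
    gas phase ⇌ dissolved gas, rate k2*(csat - [dissolved gas]) (k2 = 0.21 /h, csat = 200 mM)
    substrate + dissolved gas → target (k3 = 0.15 /M/h)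
    target ⇌ isomer of the product (K4 = 0.18, k4 = 0.042 /h)
    dissolved gas → decomposed reagent (k5 = 0.63 /h)

Count the gas first. Its half-life against decomposition, 1.1 h, is short against the run, so take dissolved gas as held at 50.0 mM. Now carry the crossover, the fraction of the charge at which both steps take substrate equally: 5.68%. Above it the dimer step leads, below it the gas step, and the charge starts far above it. At that level the gas step is a pseudo-first-order loss making 1.08 turnovers in the run. Expect 2.69% of the substrate left and 14.4% of the charge through the gas step. The isomer relaxes quickly, which leaves 12.2% as target. Read that as the high side: the held level leaves out the gas that the substrate takes, at the start 0.225 /h against 0.840 /h for transfer and decomposition together.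

Don't touch the transfer coefficient if saturation can move: doubling it lifts the level to 80.0 mM, doubling saturation to 100 mM, which gives 20.9%.

The forecast, holding that “dimerisation takes most of the substrate”, gives 10.9%, south and 18.8%. The flask gives 10.9%, south (a gain of 7.8 percentage points, against 5.3 points for west) and 18.7%.

The target stands below my figure. With 0.38 M of substrate, the crossover becomes 22.4%, the same count gives 26.1%, and that neighbour flask gives 25.0%. This flask has not quite come to rest: its 2.7% of substrate lies below the crossover. After 60.0 d the substrate stands at 0%, the homo dimer at 84.9%, and the target at 12.8%, while decomposed reagent has climbed to 45.2 M.

(All constants are those of an exercise; the rest is arithmetic.)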